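**Retrosynthetic overview**

1. Numbering and feature: the hydrindane is numbered as indane (C1 and C4 methyl carbinols, C3a/C7a trans ring fusion, C6 spiro; ring B six-membered, ring C five-membered); ring A is C6–C1′(=O)–C2′(prenyl)2–C3′(OH)=C4′(acyl)–C5′(=O). In ring C, C7–C7a–C1–C2 are the four carbons of methyl acetoacetate and C3–C3a–C4(CH3)–C5 are an isoprene unit.
2. Ring A is made last: gem-diprenylation at C2′, Claisen ring closure C4′–C5′, and C1′–C2′ by acylating the dianion of 6-methylheptane-2,4-dione with a lactone that bridges the C4 oxygen and C6.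
3. Ring B and that lactone come from one Mn(OAc)3 radical cyclisation of a malonate onto the isopropenyl group (C5–C6, then C4–O). The lactone tells the two carbonyls on C6 apart, so the spiro centre follows from C4.
4. The malonate arm (C6–C7) is added by Michael addition to a 2-methylidene ketone, and the C1 carbinol by methyl addition to the ketone.
5. Ring C is made first, in one flask: γ-alkylation of the acetoacetate dianion by isoprene dibromide (C2–C3), then asymmetric palladium-catalysed allylic alkylation (C3a–C7a). Ring order: C, B, A.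

Key step: step 1

Remarks on the chemistry:
- Convention: β is the face of H-3a, α the face of H-7a. The target has 1β-OH, 1α-CH3, 4α-OH, 4β-CH3, C1′ on the α face of C6 and C5′ on the β face.
- Assumption: the (R,R) antipode of the diphosphine is written in step 1. The sense of induction for this ring closure is assumed; the (S,S) ligand would be used if it proves opposite.

**Step 1**
Reactants: 1 methyl acetoacetate; 2 (E)-1,4-dibromo-2-methylbut-2-ene
Product: 5 methyl (1R,5S)-2-oxo-5-(prop-1-en-2-yl)cyclopentane-1-carboxylate, via acetoacetate dianion 3 (not isolated), via bromo keto ester enolate 4 (not isolated)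
Conditions: NaH (1.1 equiv), THF, 0 °C; n-BuLi (1.05 equiv), 0 °C; cannulate into 2 (1.1 equiv), THF, −78 → −30 °C; then Pd2(dba)3·CHCl3 (2.5 mol %), (1R,2R)-N,N′-bis[2-(diphenylphosphino)benzoyl]cyclohexane-1,2-diamine (7.5 mol %), −30 °C → rt; aq. NH4Cl
Reagents that add atoms: none
Why: The dianion 3 reacts at its more basic γ-carbon by SN2 at the CH2Br of 2 that sits on the CH= carbon (a prenyl-type, γ,γ-disubstituted and less hindered terminus), which forms C2–C3 and leaves enolate 4; zerovalent palladium then ionises the remaining allylic bromide to a 2-methyl-π-allyl complex and the β-ketoester carbon attacks its inner terminus, which forms C3a–C7a (Tsuji–Trost allylic alkylation). The closest known reactions are the γ-alkylation of acetoacetate dianions with 1,4-dihalobut-2-enes and the palladium-catalysed cyclisation of 3-oxooct-6-enoates carrying an allylic leaving group at C8 to 2-alkenylcyclopentanone esters. Ring C closes in the 5-exo mode at C3a; the 7-endo mode at the CH2 terminus is disfavoured. C3a is controlled by the chiral diphosphine on palladium, because the two faces of the π-allyl unit exchange by π–σ–π at the unsubstituted CH2 terminus and the ligand decides which complex is attacked; C7a is the acidic β-ketoester carbon and settles trans to the isopropenyl group. The step needs site selectivity in the first displacement and no racemic background closure: the trisubstituted alkene of 2 makes the two CH2Br groups unequal, inverse addition at −78 °C holds back double alkylation, and any enol ether formed by O-alkylation should be re-ionised by zerovalent palladium to the same π-allyl enolate pair.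

**Step 2**
Reactants: 5 methyl (1R,5S)-2-oxo-5-(prop-1-en-2-yl)cyclopentane-1-carboxylate
Product: 6 methyl (6R,7S)-7-(prop-1-en-2-yl)-1,4-dioxaspiro[4.4]nonane-6-carboxylate
Conditions: HOCH2CH2OH (5 equiv), pyridinium p-toluenesulfonate (0.1 equiv), benzene, reflux, azeotropic removal of water
Reagents that add atoms: ethylene glycol, OCCO
Why: Acid-catalysed ketalisation (dioxolane formation) masks the C1 ketone so that only the ester is reduced next, the weak pyridinium acid should leave the isopropenyl group and C3a untouched, and C7a stays trans.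

**Step 3**
Reactants: 6 methyl (6R,7S)-7-(prop-1-en-2-yl)-1,4-dioxaspiro[4.4]nonane-6-carboxylate
Product: 7 [(6S,7S)-7-(prop-1-en-2-yl)-1,4-dioxaspiro[4.4]nonan-6-yl]methanol
Conditions: LiAlH4 (1.2 equiv), THF, 0 °C; aq. NaOH work-up
Reagents that add atoms: none
Why: LiAlH4 reduction of the ester to the primary alcohol brings C7 to the alcohol level, while the ketal and the 1,1-disubstituted alkene are inert to hydride.

**Step 4**
Reactants: 7 [(6S,7S)-7-(prop-1-en-2-yl)-1,4-dioxaspiro[4.4]nonan-6-yl]methanol
Product: 8 (2S,3S)-2-(hydroxymethyl)-3-(prop-1-en-2-yl)cyclopentan-1-one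
Conditions: 1 M aq. HCl, THF, 0 °C → rt
Reagents that add atoms: water, O
Why: Aqueous acid hydrolysis of the dioxolane returns the ketone, and brief exposure at or below room temperature should limit acid-catalysed β-elimination of the β-hydroxy ketone.

**Step 5**
Reactants: 8 (2S,3S)-2-(hydroxymethyl)-3-(prop-1-en-2-yl)cyclopentan-1-one; 9 dimethyl malonate
Product: 12 dimethyl 2-{[(1R,5S)-2-oxo-5-(prop-1-en-2-yl)cyclopentyl]methyl}propanedioate, via keto mesylate 10 (not isolated), via methylidene ketone 11 (not isolated)
Conditions: MsCl (1.1 equiv), Et3N (2.5 equiv), CH2Cl2, −20 → 0 °C; cold aqueous wash; then 9 (3 equiv), NaOMe (0.2 equiv), MeOH, 0 °C → rt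
Reagents that add atoms: none
Why: Mesylation and E1cB elimination give the 2-methylidene ketone, which should take up the malonate anion in a Michael addition (forming C6–C7) faster than it isomerises to the endocyclic enone; C7a is set by protonation of the ketone enolate and equilibrates under methoxide to the trans relationship with the C3a isopropenyl group.

**Step 6**
Reactants: 12 dimethyl 2-{[(1R,5S)-2-oxo-5-(prop-1-en-2-yl)cyclopentyl]methyl}propanedioate
Product: 13 dimethyl 2-{[(1R,2S,5S)-2-hydroxy-2-methyl-5-(prop-1-en-2-yl)cyclopentyl]methyl}propanedioate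
Conditions: MeMgBr (3 equiv), anhydrous CeCl3 (3 equiv), THF, −78 °C; AcOH, −78 °C
Reagents that add atoms: methylmagnesium bromide, C[Mg]Br
Why: The first equivalent of reagent turns the malonate into its enolate, which shields both esters, and the weakly basic organocerium reagent (CeCl3-mediated Grignard 1,2-addition) should then attack the C1 ketone without enolisation from the α face, anti to the neighbouring C7a side chain, so that the new hydroxyl is β and cis to the C7 arm (C1 set by substrate control).

**Step 7**
Reactants: 13 dimethyl 2-{[(1R,2S,5S)-2-hydroxy-2-methyl-5-(prop-1-en-2-yl)cyclopentyl]methyl}propanedioate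
Product: 14 methyl (1R,2S,5S,6R,8R)-5-hydroxy-1,5-dimethyl-9-oxo-10-oxatricyclo[6.2.1.0^2,6]undecane-8-carboxylate
Conditions: Mn(OAc)3·2H2O (2.2 equiv), degassed AcOH, 70 °C
Reagents that add atoms: none
Why: In this Mn(OAc)3 oxidative radical cyclisation the malonyl radical at C6 adds 6-endo to the CH2 end (C5) of the isopropenyl group through a chair on the two trans, equatorial arms (5-exo closure would demand a trans-fused bicyclo[3.3.0]octane), the tertiary C4 radical is oxidised to the cation and is captured by the ester carbonyl that is 1,3-diaxial to it with loss of methyl acetate, which places the C4 oxygen axial on the α face (methyl β), sets C4, and marks the α carbonyl on C6 as the lactone and the β one as the ester.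

**Step 8**
Reactants: 14 methyl (1R,2S,5S,6R,8R)-5-hydroxy-1,5-dimethyl-9-oxo-10-oxatricyclo[6.2.1.0^2,6]undecane-8-carboxylate; 15 6-methylheptane-2,4-dione
Product: 17 methyl 1β,4α-dihydroxy-1α,4β-dimethyl-6α-(7-methyl-3,5-dioxooctanoyl)-trans-hydrindane-6β-carboxylate, via diketone dianion 16 (not isolated)
Conditions: 15 (3.5 equiv), LiN(iPr)2 (7 equiv), THF, −78 → 0 °C; add 14, −78 → −20 °C; AcOH, then aq. NH4Cl
Reagents that add atoms: none
Why: In this Claisen-type acylation of a β-diketone dianion the terminal CH2 carbanion of 16 (deprotonation at CH3 is favoured over the hindered isobutyl CH2) should attack the strained, s-cis bridged lactone carbonyl in preference to the neopentyl-type methyl ester, the expelled C4 alkoxide becomes the free 4α-hydroxyl, and excess dianion deprotonates the new triketone so that the addition cannot reverse; the lactone carbonyl thus becomes C1′ bonded to C2′.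

**Step 9**
Reactants: 17 methyl 1β,4α-dihydroxy-1α,4β-dimethyl-6α-(7-methyl-3,5-dioxooctanoyl)-trans-hydrindane-6β-carboxylate
Product: 18 spiro trione diol (target without the two prenyl groups; C2′ is CH2)
Conditions: KOtBu (5 equiv), THF, 0 → 50 °C; 1 M aq. HCl
Reagents that add atoms: none
Why: In this intramolecular Claisen (Dieckmann-type) condensation the doubly activated carbon C4′ of the triketone dianion attacks the C5′ methyl ester in a six-membered closure, the non-nucleophilic base should not cleave the C6–C1′ bond, and formation of the strongly acidic cyclic β-triketone drives the step; no bond to C6 is broken, so the spiro configuration laid down in step 7 is kept.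

**Step 10**
Reactants: 18 spiro trione diol; 19 1-bromo-3-methylbut-2-ene (prenyl bromide)
Product: 21 CNP0198642.4 (target), via monoprenyl trione 20 (not isolated)
Conditions: 19 (2.5 equiv), NaOMe (3.5 equiv), MeOH, 0 °C → rt; dilute aq. HCl
Reagents that add atoms: none
Why: C2′ is the only ring carbon that still carries hydrogens between two carbonyls, so twofold C-alkylation of the trione anion with prenyl bromide in methanol (hydrogen bonding to the enolate oxygens favours C- over O-alkylation), as in the gem-dialkylation of acylphloroglucinol-derived triones, should give the gem-diprenyl carbon; the tertiary alcohols do not react and no stereocentre is touched.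

**Compound list**

1 | methyl acetoacetate (methyl 3-oxobutanoate) | COC(=O)CC(C)=O | starting material
2 | (E)-1,4-dibromo-2-methylbut-2-ene | BrC/C(C)=C/CBr | starting material
3 | sodium lithium dianion of methyl acetoacetate | [Na+].[Li+].COC(=O)[CH-]C(=O)[CH2-] | intermediate
4 | sodium enolate of methyl (E)-8-bromo-7-methyl-3-oxooct-6-enoate | [Na+].COC(=O)[CH-]C(=O)CC/C=C(\C)CBr | intermediate
5 | methyl (1R,5S)-2-oxo-5-(prop-1-en-2-yl)cyclopentane-1-carboxylate | COC(=O)[C@@H]1[C@H](CCC1=O)C(C)=C | intermediate
6 | methyl (6R,7S)-7-(prop-1-en-2-yl)-1,4-dioxaspiro[4.4]nonane-6-carboxylate | COC(=O)[C@@H]1[C@H](CCC12OCCO2)C(C)=C | intermediate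
7 | [(6S,7S)-7-(prop-1-en-2-yl)-1,4-dioxaspiro[4.4]nonan-6-yl]methanol | OC[C@@H]1[C@H](CCC12OCCO2)C(C)=C | intermediate
8 | (2S,3S)-2-(hydroxymethyl)-3-(prop-1-en-2-yl)cyclopentan-1-one | OC[C@@H]1[C@H](CCC1=O)C(C)=C | intermediate
9 | dimethyl malonate | COC(=O)CC(=O)OC | starting material
10 | [(1S,5S)-2-oxo-5-(prop-1-en-2-yl)cyclopentyl]methyl methanesulfonate | CS(=O)(=O)OC[C@@H]1[C@H](CCC1=O)C(C)=C | intermediate
11 | (3R)-2-methylidene-3-(prop-1-en-2-yl)cyclopentan-1-one | C=C1[C@H](CCC1=O)C(C)=C | intermediate
12 | dimethyl 2-{[(1R,5S)-2-oxo-5-(prop-1-en-2-yl)cyclopentyl]methyl}propanedioate | COC(=O)C(C[C@@H]1[C@H](CCC1=O)C(C)=C)C(=O)OC | intermediate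
13 | dimethyl 2-{[(1R,2S,5S)-2-hydroxy-2-methyl-5-(prop-1-en-2-yl)cyclopentyl]methyl}propanedioate | COC(=O)C(C[C@@H]1[C@H](CC[C@]1(C)O)C(C)=C)C(=O)OC | intermediate
14 | methyl (1R,2S,5S,6R,8R)-5-hydroxy-1,5-dimethyl-9-oxo-10-oxatricyclo[6.2.1.0^2,6]undecane-8-carboxylate (trans-hydrindane with 1β-OH, 1α-CH3, 4β-CH3, lactone from the 4α-oxygen to the 6α-carbonyl, 6β-CO2CH3) | COC(=O)[C@]12C[C@@H]3[C@H](CC[C@]3(C)O)[C@](C)(OC1=O)C2 | intermediate
15 | 6-methylheptane-2,4-dione | CC(=O)CC(=O)CC(C)C | starting material
16 | dilithium dianion of 6-methylheptane-2,4-dione (C1 and C3 deprotonated) | [Li+].[Li+].[CH2-]C(=O)[CH-]C(=O)CC(C)C | intermediate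
17 | methyl 1β,4α-dihydroxy-1α,4β-dimethyl-6α-(7-methyl-3,5-dioxooctanoyl)-trans-hydrindane-6β-carboxylate (3aβ-H, 7aα-H) | COC(=O)[C@@]1(C(=O)CC(=O)CC(=O)CC(C)C)C[C@@H]2[C@H](CC[C@]2(C)O)[C@](C)(O)C1 | intermediate
18 | spiro trione diol: 1β,4α-dihydroxy-1α,4β-dimethyl-trans-hydrindane spiro-fused at C6 to ring A = 3′-hydroxy-4′-(3-methylbutanoyl)cyclohex-3′-ene-1′,5′-dione, C1′ on the α face and C5′ on the β face, C2′ = CH2 | C1C(=O)[C@@]2(C[C@@H]3[C@H](CC[C@]3(C)O)[C@](C)(O)C2)C(=O)C(C(=O)CC(C)C)=C1O | intermediate
19 | 1-bromo-3-methylbut-2-ene (prenyl bromide) | CC(C)=CCBr | starting material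
20 | monoprenyl trione: 18 with one 3-methylbut-2-enyl group on C2′ (either configuration at C2′) | CC(C)=CCC1C(=O)[C@@]2(C[C@@H]3[C@H](CC[C@]3(C)O)[C@](C)(O)C2)C(=O)C(C(=O)CC(C)C)=C1O | intermediate
21 | CNP0198642.4: 18 with two 3-methylbut-2-enyl groups on C2′ (C1 S, C3a S, C4 R, C6 S, C7a R in the numbering used here) | CC(C)=CCC1(CC=C(C)C)C(=O)[C@@]2(C[C@@H]3[C@H](CC[C@]3(C)O)[C@](C)(O)C2)C(=O)C(C(=O)CC(C)C)=C1O | target

**Step count**

Total: 10 steps. Longest linear sequence: 10 steps (1 and 2 to 21).

**Steps most likely to fail**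

Step 1. The first displacement may take place at the wrong allylic terminus or twice, and the ring closure may run in part through an uncatalysed, racemic pathway or with poor facial discrimination on the π-allyl complex.
- The fallback sets out from 1 and comes back at 7; it replaces catalyst control by auxiliary control and the dibromide by an electrophile with one allylic terminus.
- Transesterification of 1 with (1R,2S,5R)-8-phenylmenthol (toluene, reflux, DMAP) should give (1R,2S,5R)-5-methyl-2-(2-phenylpropan-2-yl)cyclohexyl 3-oxobutanoate F1.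
- Its sodium lithium dianion F2 (NaH, then n-BuLi) is alkylated with 19 to the 8-phenylmenthyl 7-methyl-3-oxooct-6-enoate F3.
- Mn(OAc)3·2H2O with Cu(OAc)2·H2O in AcOH should close ring C by 5-exo cyclisation of the β-ketoester radical, divalent copper turning the tertiary radical into the isopropenyl group, to give the 8-phenylmenthyl (1R,5S)-2-oxo-5-(prop-1-en-2-yl)cyclopentane-1-carboxylate F4. The aryl group of the auxiliary shields one face of the radical, and the C3a diastereomers are separable.
- Ketalisation as in step 2 gives the dioxolane ester F5, and LiAlH4 releases the auxiliary and gives 7.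
- The sense of induction of the auxiliary is assumed; its antipode would be used otherwise.

Step 7. After the 6-endo closure the oxidised tertiary centre may lose a proton or take up acetate instead of closing the lactone, and the C1 hydroxyl may lactonise onto the malonate in hot acetic acid before the radical forms.
- The fallback sets out from 13 and comes back at 14; it avoids oxidant and hot acid.
- Bromination of the malonate carbon (CBr4, DBU, THF, 0 °C) gives dimethyl 2-bromo-2-{[(1R,2S,5S)-2-hydroxy-2-methyl-5-(prop-1-en-2-yl)cyclopentyl]methyl}propanedioate F6.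
- Atom-transfer radical cyclisation ((Bu3Sn)2 (0.1 equiv), benzene, sunlamp) should close ring B 6-endo and give the tertiary C4 bromide F7 (either C4 epimer).
- Warming in DMF ionises the C–Br bond, and the axial ester closes the lactone with loss of bromomethane to give 14.

Step 8. The dianion may attack the methyl ester as well as the lactone carbonyl, which would erode the spiro configuration, or the liberated C4 alkoxide may reverse the acylation.
- The fallback sets out from 14 and comes back at 17.
- Me2AlN(OMe)Me (from AlMe3 and MeNH(OMe)·HCl, CH2Cl2) should open only the lactone and give the hydroxy N-methoxy-N-methylamide F8.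
- TMSOTf and 2,6-lutidine cap both tertiary hydroxyls to give the bis(trimethylsilyl) ether F9.
- The dianion 16 adds to the amide to form a chelated adduct that can neither revert nor add twice; work-up gives the silylated triketo ester F10.
- Dilute acid removes the silyl groups and gives 17.

**Further compounds**

F1 | step 1 | (1R,2S,5R)-5-methyl-2-(2-phenylpropan-2-yl)cyclohexyl 3-oxobutanoate | C[C@@H]1CC[C@H]([C@@H](C1)OC(=O)CC(C)=O)C(C)(C)c1ccccc1
F2 | step 1 | sodium lithium dianion of F1 | [Na+].[Li+].C[C@@H]1CC[C@H]([C@@H](C1)OC(=O)[CH-]C(=O)[CH2-])C(C)(C)c1ccccc1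
F3 | step 1 | (1R,2S,5R)-5-methyl-2-(2-phenylpropan-2-yl)cyclohexyl 7-methyl-3-oxooct-6-enoate | C[C@@H]1CC[C@H]([C@@H](C1)OC(=O)CC(=O)CCC=C(C)C)C(C)(C)c1ccccc1
F4 | step 1 | (1R,2S,5R)-5-methyl-2-(2-phenylpropan-2-yl)cyclohexyl (1R,5S)-2-oxo-5-(prop-1-en-2-yl)cyclopentane-1-carboxylate | C[C@@H]1CC[C@H]([C@@H](C1)OC(=O)[C@@H]2[C@H](CCC2=O)C(C)=C)C(C)(C)c3ccccc3
F5 | step 1 | (1R,2S,5R)-5-methyl-2-(2-phenylpropan-2-yl)cyclohexyl (6R,7S)-7-(prop-1-en-2-yl)-1,4-dioxaspiro[4.4]nonane-6-carboxylate | C[C@@H]1CC[C@H]([C@@H](C1)OC(=O)[C@@H]2[C@H](CCC23OCCO3)C(C)=C)C(C)(C)c4ccccc4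
F6 | step 7 | dimethyl 2-bromo-2-{[(1R,2S,5S)-2-hydroxy-2-methyl-5-(prop-1-en-2-yl)cyclopentyl]methyl}propanedioate | COC(=O)C(Br)(C[C@@H]1[C@H](CC[C@]1(C)O)C(C)=C)C(=O)OC
F7 | step 7 | dimethyl 4-bromo-1β-hydroxy-1α,4-dimethyl-trans-hydrindane-6,6-dicarboxylate (either configuration at C4) | COC(=O)C1(C(=O)OC)C[C@@H]2[C@H](CC[C@]2(C)O)C(C)(Br)C1
F8 | step 8 | methyl 1β,4α-dihydroxy-6α-[methoxy(methyl)carbamoyl]-1α,4β-dimethyl-trans-hydrindane-6β-carboxylate | COC(=O)[C@@]1(C(=O)N(C)OC)C[C@@H]2[C@H](CC[C@]2(C)O)[C@](C)(O)C1
F9 | step 8 | 1,4-bis(trimethylsilyl) ether of F8 | COC(=O)[C@@]1(C(=O)N(C)OC)C[C@@H]2[C@H](CC[C@]2(C)O[Si](C)(C)C)[C@](C)(O[Si](C)(C)C)C1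
F10 | step 8 | 1,4-bis(trimethylsilyl) ether of 17 | COC(=O)[C@@]1(C(=O)CC(=O)CC(=O)CC(C)C)C[C@@H]2[C@H](CC[C@]2(C)O[Si](C)(C)C)[C@](C)(O[Si](C)(C)C)C1
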